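The benzenoid ring of the indole (C3a, C4–C7, C7a) is cut into two pieces. One is the C2=C3 bond of a pyrrole that already carries the pyrimidine at its C4 (indole C3). The other is a four-carbon arm in which C4–OH is a latent ketene carbonyl and C6–Br sits on the central alkene carbon, so the meta OH/Br pattern follows from connectivity alone. The precursor is an (E)-α-bromovinyl diazomethyl ketone on C2 of the N-tosylpyrrole. Its irradiation expels N2, makes C5–C6 by Wolff shift and C3a–C4 by 6π closure, and gives the 6-bromo-4-hydroxyindole after enolisation. The pyrimidine travels as its inert 2,4-dimethoxy form and becomes the 4-amino-2-bromo ring afterwards.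

Key step: step 7

Remark on the chemistry: the target has no stereocentre; the only stereochemical element in the route is the C=C geometry of 7, 8 and 10–12, where E (bromine outranks the acyl carbon) means that the pyrrole and the acyl or ketene arm lie on the same side. Tosyl = 4-methylbenzenesulfonyl.

Step 1
Reactants: 1 4-bromo-1H-pyrrole-2-carbaldehyde
Product: 2 4-bromo-1-tosyl-1H-pyrrole-2-carbaldehyde
Conditions: NaH, TsCl, THF, 0 °C → 20 °C
Reagents that add atoms: 4-methylbenzenesulfonyl chloride, Cc1ccc(cc1)S(=O)(=O)Cl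
Why: N-Sulfonylation of the sodium pyrrolide is routine, and placing it before the coupling suppresses the reductive debromination that N–H 4-bromopyrroles with a 2-acyl group tend to suffer under Suzuki conditions.

Step 2
Reactants: 2 4-bromo-1-tosyl-1H-pyrrole-2-carbaldehyde; 3 (2,4-dimethoxypyrimidin-5-yl)boronic acid
Product: 4 4-(2,4-dimethoxypyrimidin-5-yl)-1-tosyl-1H-pyrrole-2-carbaldehyde
Conditions: Pd(dppf)Cl2 (5 mol %), K3PO4, dioxane/H2O (10:1), 70 °C
Reagents that add atoms: none
Why: Suzuki–Miyaura coupling of an electron-poor heteroaryl bromide (the only C–Br bond present at this stage) with a widely used heteroarylboronic acid, where the phosphate base, little water and moderate temperature spare the N-tosyl group and limit protodeboronation.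

Step 3
Reactants: 5 methyl 2-[bis(2,2,2-trifluoroethoxy)phosphoryl]acetate
Product: 6 methyl 2-bromo-2-[bis(2,2,2-trifluoroethoxy)phosphoryl]acetate (racemic)
Conditions: NaH, THF, 0 °C; Br2, −78 °C → 0 °C
Reagents that add atoms: bromine, BrBr
Why: Electrophilic bromination of the stabilised phosphonoacetate carbanion, in which the new C–Br stereocentre is racemic and disappears in step 4, and minor non- and dibrominated phosphonates are removed by chromatography.

Step 4
Reactants: 4 4-(2,4-dimethoxypyrimidin-5-yl)-1-tosyl-1H-pyrrole-2-carbaldehyde; 6 methyl 2-bromo-2-[bis(2,2,2-trifluoroethoxy)phosphoryl]acetate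
Product: 7 methyl (E)-2-bromo-3-[4-(2,4-dimethoxypyrimidin-5-yl)-1-tosyl-1H-pyrrol-2-yl]prop-2-enoate (pyrrole cis to CO2Me)
Conditions: 6, t-BuOK, 18-crown-6, THF, −78 °C; then 4, −78 °C → −40 °C
Reagents that add atoms: none
Why: Still–Gennari-type Horner–Wadsworth–Emmons olefination, in which the electron-poor trifluoroethyl phosphonate and the dissociated potassium ion make collapse of the kinetic adduct irreversible and so place the ester cis to the pyrrole (E), a geometry that simple dialkyl bromophosphonoacetates or the bromo ylide do not deliver reliably.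

Step 5
Reactants: 7 methyl (E)-2-bromo-3-[4-(2,4-dimethoxypyrimidin-5-yl)-1-tosyl-1H-pyrrol-2-yl]prop-2-enoate
Product: 8 (E)-2-bromo-3-[4-(2,4-dimethoxypyrimidin-5-yl)-1-tosyl-1H-pyrrol-2-yl]prop-2-enoic acid
Conditions: LiOH (1.5 equiv), THF/H2O, 0 °C → 20 °C; then 1 M HCl to pH 3
Reagents that add atoms: lithium hydroxide, [Li+].[OH-] (oxygen of the new O–H)
Why: Saponification of a methyl ester activated by the α-bromine should outrun attack of hydroxide on the sulfonyl sulfur at or below room temperature, and the syn arrangement of the vinylic H and Br disfavours elimination to the alkynoate.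

Step 6
Reactants: 8 (E)-2-bromo-3-[4-(2,4-dimethoxypyrimidin-5-yl)-1-tosyl-1H-pyrrol-2-yl]prop-2-enoic acid; 9 (trimethylsilyl)diazomethane
Product: 11 (E)-3-bromo-1-diazo-4-[4-(2,4-dimethoxypyrimidin-5-yl)-1-tosyl-1H-pyrrol-2-yl]but-3-en-2-one, via acid chloride 10 (not isolated)
Conditions: (COCl)2, DMF (cat.), CH2Cl2, 0 °C; evaporate; 9 (2 equiv, 2 M in hexanes), THF/MeCN, 0 °C
Reagents that add atoms: oxalyl chloride, O=C(Cl)C(=O)Cl (its chlorine is carried by intermediate 10 only)
Why: Acylation of the diazoalkane by an acid chloride (first stage of the Arndt–Eistert sequence) with chloride-induced loss of the silyl group, helped by the absence of an α-hydrogen (no ketene from 10) and by the twisted, trisubstituted bromoalkene being a poor dipolarophile for the bulky reagent at 0 °C.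

Step 7
Reactants: 11 (E)-3-bromo-1-diazo-4-[4-(2,4-dimethoxypyrimidin-5-yl)-1-tosyl-1H-pyrrol-2-yl]but-3-en-2-one
Product: 14 6-bromo-3-(2,4-dimethoxypyrimidin-5-yl)-1-tosyl-1H-indol-4-ol, via dienylketene 12 (not isolated), via cyclohexadienone tautomer 13 (not isolated)
Conditions: hν (365 nm LED), dry degassed ClCH2CH2Cl (0.005 M), 20 °C until N2 evolution stops; then 80 °C, 1 h, dark
Reagents that add atoms: none
Why: Excitation of the diazoketone expels N2 while the 1-bromovinyl group shifts to the former diazo carbon (Wolff rearrangement, new C5–C6 bond), which gives dienylketene 12, a hexatriene made of the ketene C=C, the bromoalkene and the pyrrole C2=C3 bond. A thermal disrotatory 6π electrocyclisation joins the ketene carbon to pyrrole C3 (new C3a–C4 bond, closure of the six-membered carbocycle), and dienone 13 enolises at once to phenol 14, so the transient C3a–H centre leaves no stereocentre behind. The closest known reaction types are the photochemical Wolff route to vinylketenes and the dienylketene-to-phenol finish of the Danheiser benzannulation, the thermolysis of 4-hetarylcyclobutenones, and the acetic anhydride cyclisation of pyrrolyl Stobbe half-esters to 4-acetoxyindoles. Closure at C3 instead of nitrogen is secured by the N-tosyl group, which leaves nitrogen no hydrogen to lose and favours the rotamer that turns C3 towards the ketene arm. The cis relation of pyrrole and ketene comes from the E alkene of 11, and ketene of the other geometry can re-enter through reversible 4π closure to a cyclobutenone during the ageing at 80 °C. Metal-free irradiation at 365 nm in a dry, dilute, non-nucleophilic medium is chosen to keep carbenoid C–H insertion at C3 (which would lead to the 5-hydroxy isomer), C–Br homolysis and capture of the ketene by water or by 14 in the background.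

Step 8
Reactants: 14 6-bromo-3-(2,4-dimethoxypyrimidin-5-yl)-1-tosyl-1H-indol-4-ol
Product: 15 6-bromo-3-(2,4-dimethoxypyrimidin-5-yl)-1-tosyl-1H-indol-4-yl acetate
Conditions: Ac2O, Et3N, DMAP (cat.), CH2Cl2, 20 °C
Reagents that add atoms: acetic anhydride, CC(=O)OC(C)=O
Why: DMAP-catalysed O-acetylation of the phenol, chosen because the acetate shields the oxygen from phosphorylation in step 10 and falls off without an extra operation in step 11.

Step 9
Reactants: 15 6-bromo-3-(2,4-dimethoxypyrimidin-5-yl)-1-tosyl-1H-indol-4-yl acetate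
Product: 17 6-bromo-3-(2,4-dioxo-1,2,3,4-tetrahydropyrimidin-5-yl)-1-tosyl-1H-indol-4-yl acetate, via bis(trimethylsilyloxy)pyrimidine 16 (not isolated)
Conditions: Me3SiCl, NaI, MeCN, 20 → 40 °C; then H2O, aq. Na2S2O3
Reagents that add atoms: chlorotrimethylsilane, C[Si](C)(C)Cl (silyl groups of intermediate 16 only; only hydrogen stays in 17)
Why: Iodotrimethylsilane formed in situ activates the ring nitrogens and iodide removes both O-methyl groups by SN2 dealkylation of the imidate-type ethers under anhydrous conditions that leave the aryl acetate, the sulfonamide and the aryl bromide alone, after which water releases the uracil.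

Step 10
Reactants: 17 6-bromo-3-(2,4-dioxo-1,2,3,4-tetrahydropyrimidin-5-yl)-1-tosyl-1H-indol-4-yl acetate
Product: 18 6-bromo-3-(2,4-dibromopyrimidin-5-yl)-1-tosyl-1H-indol-4-yl acetate
Conditions: POBr3 (4 equiv), PhNEt2, PhMe, 105 °C; ice, aq. NaHCO3
Reagents that add atoms: phosphorus oxybromide, O=P(Br)(Br)Br
Why: Bromodeoxygenation of both lactam carbonyls by O-phosphorylation and addition–elimination of bromide is the standard way from uracils to 2,4-dibromopyrimidines, and the N-tosyl and O-acetyl groups leave no free N–H or O–H to phosphorylate and keep the indole deactivated towards acid.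

Step 11
Reactants: 18 6-bromo-3-(2,4-dibromopyrimidin-5-yl)-1-tosyl-1H-indol-4-yl acetate
Product: 20 3-(4-amino-2-bromopyrimidin-5-yl)-6-bromo-1-tosyl-1H-indol-4-ol, via aminopyrimidine acetate 19 (not isolated)
Conditions: NH3 (2 M in i-PrOH), THF, sealed tube, 20 °C → 50 °C
Reagents that add atoms: ammonia, N
Why: Nucleophilic aromatic substitution of 2,4-dihalopyrimidines by ammonia prefers C4 (the position para to N1), the amino group introduced then deactivates C2–Br so that substitution stops, and the aryl acetate is ammonolysed in the same flask.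

Step 12
Reactants: 20 3-(4-amino-2-bromopyrimidin-5-yl)-6-bromo-1-tosyl-1H-indol-4-ol
Product: 21 3-(4-amino-2-bromopyrimidin-5-yl)-6-bromo-1H-indol-4-ol (target)
Conditions: NaOH (2 M aq.), dioxane, argon, 60 °C; then 1 M HCl to pH 7
Reagents that add atoms: none
Why: Hydroxide attacks the sulfonyl sulfur and releases the indolide (standard N-tosylindole cleavage), while C2–Br, deactivated by the 4-amino group and the electron-rich indolyl phenoxide, needs far harsher conditions for hydrolysis, and the alcohol-free medium avoids a sulfonate ester that could alkylate the phenoxide.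

Compound list
1 | 4-bromo-1H-pyrrole-2-carbaldehyde | O=Cc1cc(Br)c[nH]1 | starting material
2 | 4-bromo-1-tosyl-1H-pyrrole-2-carbaldehyde | O=Cc1cc(Br)cn1S(=O)(=O)c1ccc(C)cc1 | intermediate
3 | (2,4-dimethoxypyrimidin-5-yl)boronic acid | COc1ncc(B(O)O)c(OC)n1 | starting material
4 | 4-(2,4-dimethoxypyrimidin-5-yl)-1-tosyl-1H-pyrrole-2-carbaldehyde | O=Cc1cc(-c2cnc(OC)nc2OC)cn1S(=O)(=O)c1ccc(C)cc1 | intermediate
5 | methyl 2-[bis(2,2,2-trifluoroethoxy)phosphoryl]acetate | COC(=O)CP(=O)(OCC(F)(F)F)OCC(F)(F)F | starting material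
6 | methyl 2-bromo-2-[bis(2,2,2-trifluoroethoxy)phosphoryl]acetate (racemic) | COC(=O)C(Br)P(=O)(OCC(F)(F)F)OCC(F)(F)F | intermediate
7 | methyl (E)-2-bromo-3-[4-(2,4-dimethoxypyrimidin-5-yl)-1-tosyl-1H-pyrrol-2-yl]prop-2-enoate | COC(=O)/C(Br)=C\c1cc(-c2cnc(OC)nc2OC)cn1S(=O)(=O)c1ccc(C)cc1 | intermediate
8 | (E)-2-bromo-3-[4-(2,4-dimethoxypyrimidin-5-yl)-1-tosyl-1H-pyrrol-2-yl]prop-2-enoic acid | OC(=O)/C(Br)=C\c1cc(-c2cnc(OC)nc2OC)cn1S(=O)(=O)c1ccc(C)cc1 | intermediate
9 | (trimethylsilyl)diazomethane | C[Si](C)(C)C=[N+]=[N-] | starting material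
10 | (E)-2-bromo-3-[4-(2,4-dimethoxypyrimidin-5-yl)-1-tosyl-1H-pyrrol-2-yl]prop-2-enoyl chloride (not isolated) | ClC(=O)/C(Br)=C\c1cc(-c2cnc(OC)nc2OC)cn1S(=O)(=O)c1ccc(C)cc1 | intermediate
11 | (E)-3-bromo-1-diazo-4-[4-(2,4-dimethoxypyrimidin-5-yl)-1-tosyl-1H-pyrrol-2-yl]but-3-en-2-one | [N-]=[N+]=CC(=O)/C(Br)=C\c1cc(-c2cnc(OC)nc2OC)cn1S(=O)(=O)c1ccc(C)cc1 | intermediate
12 | (E)-3-bromo-4-[4-(2,4-dimethoxypyrimidin-5-yl)-1-tosyl-1H-pyrrol-2-yl]buta-1,3-dien-1-one (dienylketene, not isolated) | O=C=C/C(Br)=C\c1cc(-c2cnc(OC)nc2OC)cn1S(=O)(=O)c1ccc(C)cc1 | intermediate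
13 | 6-bromo-3-(2,4-dimethoxypyrimidin-5-yl)-1-tosyl-1,3a-dihydro-4H-indol-4-one (racemic at C3a, transient, not isolated) | O=C1C=C(Br)C=C2N(S(=O)(=O)c3ccc(C)cc3)C=C(c3cnc(OC)nc3OC)C12 | intermediate
14 | 6-bromo-3-(2,4-dimethoxypyrimidin-5-yl)-1-tosyl-1H-indol-4-ol | COc1ncc(-c2cn(S(=O)(=O)c3ccc(C)cc3)c3cc(Br)cc(O)c23)c(OC)n1 | intermediate
15 | 6-bromo-3-(2,4-dimethoxypyrimidin-5-yl)-1-tosyl-1H-indol-4-yl acetate | COc1ncc(-c2cn(S(=O)(=O)c3ccc(C)cc3)c3cc(Br)cc(OC(C)=O)c23)c(OC)n1 | intermediate
16 | 6-bromo-3-[2,4-bis(trimethylsilyloxy)pyrimidin-5-yl]-1-tosyl-1H-indol-4-yl acetate (not isolated) | C[Si](C)(C)Oc1ncc(-c2cn(S(=O)(=O)c3ccc(C)cc3)c3cc(Br)cc(OC(C)=O)c23)c(O[Si](C)(C)C)n1 | intermediate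
17 | 6-bromo-3-(2,4-dioxo-1,2,3,4-tetrahydropyrimidin-5-yl)-1-tosyl-1H-indol-4-yl acetate | O=c1[nH]cc(-c2cn(S(=O)(=O)c3ccc(C)cc3)c3cc(Br)cc(OC(C)=O)c23)c(=O)[nH]1 | intermediate
18 | 6-bromo-3-(2,4-dibromopyrimidin-5-yl)-1-tosyl-1H-indol-4-yl acetate | Brc1ncc(-c2cn(S(=O)(=O)c3ccc(C)cc3)c3cc(Br)cc(OC(C)=O)c23)c(Br)n1 | intermediate
19 | 3-(4-amino-2-bromopyrimidin-5-yl)-6-bromo-1-tosyl-1H-indol-4-yl acetate (not isolated) | Nc1nc(Br)ncc1-c1cn(S(=O)(=O)c2ccc(C)cc2)c2cc(Br)cc(OC(C)=O)c12 | intermediate
20 | 3-(4-amino-2-bromopyrimidin-5-yl)-6-bromo-1-tosyl-1H-indol-4-ol | Nc1nc(Br)ncc1-c1cn(S(=O)(=O)c2ccc(C)cc2)c2cc(Br)cc(O)c12 | intermediate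
21 | 3-(4-amino-2-bromopyrimidin-5-yl)-6-bromo-1H-indol-4-ol | Nc1nc(Br)ncc1-c1c[nH]c2cc(Br)cc(O)c12 | target

Total step count: 12.
Longest linear sequence: 11 (steps 1, 2 and 4–12). Step 3 is a one-step side branch.

Steps most likely to fail

1. Step 7.
- The ketene may be intercepted by moisture or by the phenol already formed before it closes.
- The excited bromoenone may lose bromine.
- The carbene may react before the vinyl shift takes place.
- The fallback sets out from 11 and separates homologation from ring closure. Wolff rearrangement catalysed by AgO2CPh with Et3N in THF/H2O in the dark (Arndt–Eistert homologation) should give (E)-3-bromo-4-[4-(2,4-dimethoxypyrimidin-5-yl)-1-tosyl-1H-pyrrol-2-yl]but-3-enoic acid F1.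
- Heating F1 in Ac2O with NaOAc should close C3a–C4 through the mixed anhydride and acetylate the phenol in the same flask. These are the conditions used for Stobbe half-acids of pyrrole aldehydes.
- The fallback comes back to the route at 15, so step 8 is no longer needed.

2. Step 6.
- The diazoalkane may add as a dipole across the bromoenoyl double bond.
- Chloride may scramble the alkene geometry by addition–elimination while the acid chloride is made.
- The fallback sets out from 8 and installs the diazo group by diazo transfer instead of acylation. Coupling with MeNHOMe·HCl (EDC·HCl, i-Pr2NEt, CH2Cl2) should give (E)-2-bromo-N-methoxy-N-methyl-3-[4-(2,4-dimethoxypyrimidin-5-yl)-1-tosyl-1H-pyrrol-2-yl]prop-2-enamide F2.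
- MeMgBr in THF at −78 °C should give (E)-3-bromo-4-[4-(2,4-dimethoxypyrimidin-5-yl)-1-tosyl-1H-pyrrol-2-yl]but-3-en-2-one F3.
- LiN(SiMe3)2 and then CF3CO2CH2CF3 at −78 °C should give (E)-5-bromo-1,1,1-trifluoro-6-[4-(2,4-dimethoxypyrimidin-5-yl)-1-tosyl-1H-pyrrol-2-yl]hex-5-ene-2,4-dione F4, which is used crude.
- MsN3, Et3N and H2O in MeCN then perform the detrifluoroacetylative diazo transfer. This method was developed for conjugated diazoketones. The fallback comes back at 11.

3. Step 10.
- Hot POBr3 may leave the hindered C4 position incompletely substituted.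
- It may cleave the acetate, with phosphorylation of the phenol following.
- It may brominate indole C2 through traces of free bromine.
- The fallback sets out from 17 and brings in the C2 bromine by late halogen exchange. POCl3 with PhNEt2 at reflux should give 6-bromo-3-(2,4-dichloropyrimidin-5-yl)-1-tosyl-1H-indol-4-yl acetate F5.
- NH3 in i-PrOH/THF should give 3-(4-amino-2-chloropyrimidin-5-yl)-6-bromo-1-tosyl-1H-indol-4-ol F6.
- Me3SiBr in propionitrile at reflux should exchange C2–Cl for C2–Br on the N-silylated pyrimidinium, with the more volatile Me3SiCl distilling off. After aqueous work-up the fallback comes back at 20.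

Further compounds
F1 | step 7 | (E)-3-bromo-4-[4-(2,4-dimethoxypyrimidin-5-yl)-1-tosyl-1H-pyrrol-2-yl]but-3-enoic acid | OC(=O)C/C(Br)=C\c1cc(-c2cnc(OC)nc2OC)cn1S(=O)(=O)c1ccc(C)cc1
F2 | step 6 | (E)-2-bromo-N-methoxy-N-methyl-3-[4-(2,4-dimethoxypyrimidin-5-yl)-1-tosyl-1H-pyrrol-2-yl]prop-2-enamide | CON(C)C(=O)/C(Br)=C\c1cc(-c2cnc(OC)nc2OC)cn1S(=O)(=O)c1ccc(C)cc1
F3 | step 6 | (E)-3-bromo-4-[4-(2,4-dimethoxypyrimidin-5-yl)-1-tosyl-1H-pyrrol-2-yl]but-3-en-2-one | CC(=O)/C(Br)=C\c1cc(-c2cnc(OC)nc2OC)cn1S(=O)(=O)c1ccc(C)cc1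
F4 | step 6 | (E)-5-bromo-1,1,1-trifluoro-6-[4-(2,4-dimethoxypyrimidin-5-yl)-1-tosyl-1H-pyrrol-2-yl]hex-5-ene-2,4-dione | O=C(CC(=O)/C(Br)=C\c1cc(-c2cnc(OC)nc2OC)cn1S(=O)(=O)c1ccc(C)cc1)C(F)(F)F
F5 | step 10 | 6-bromo-3-(2,4-dichloropyrimidin-5-yl)-1-tosyl-1H-indol-4-yl acetate | Clc1ncc(-c2cn(S(=O)(=O)c3ccc(C)cc3)c3cc(Br)cc(OC(C)=O)c23)c(Cl)n1
F6 | step 10 | 3-(4-amino-2-chloropyrimidin-5-yl)-6-bromo-1-tosyl-1H-indol-4-ol | Nc1nc(Cl)ncc1-c1cn(S(=O)(=O)c2ccc(C)cc2)c2cc(Br)cc(O)c12
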